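The route rests on opening the seven-membered ring at C8–C9 (guaiane numbering). That leaves the cyclopentene ring of ring-contracted (S)-limonene carrying, on adjacent atoms, the C1 isopropenyl group (C10=C9, C14 methyl) and, on C5, a C6–C7 arm that ends in the C8 aldehyde; C7 bears the silylated C11 carbinol. In one operation a Me2AlCl-promoted type-two carbonyl-ene reaction bonds C9 to C8, closes the seven-membered ring C1–C5–C6–C7–C8–C9–C10, shifts the alkene to C10=C14 and sets the C8 carbinol cis to the C7 side chain, as in the target. Hydrogenation at C10, two acylations and C3 allylic oxidation then finish the synthesis.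

Key step: step 11

Remark on the chemistry: guaiane numbering is also used for the open-chain precursors; because the six-centre ene transition state needs the aluminium-bound oxygen pseudo-axial over C10–C14 while the bulky C11 group on C7 stays pseudo-equatorial, the closure is expected to give the C8 hydroxyl cis to the C7 side chain (8R, as in the target), and the route is laid out on that outcome.

Step 1
Reactants: 1 (S)-limonene [(4S)-1-methyl-4-(prop-1-en-2-yl)cyclohex-1-ene]
Product: 2 (4S)-1,2-epoxy-p-menth-8-ene (limonene 1,2-oxide; both epoxide diastereomers)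
Conditions: mCPBA (1.0 equiv), CH2Cl2, 0 °C
Reagents that add atoms: mCPBA (3-chloroperoxybenzoic acid), OOC(=O)c1cccc(Cl)c1
Why: Prilezhaev epoxidation, in which the electrophilic peracid takes the electron-rich trisubstituted ring alkene far faster than the 1,1-disubstituted isopropenyl group; the configuration of the two epoxide carbons does not matter because both become carbonyl carbons.

Step 2
Reactants: 2 (4S)-1,2-epoxy-p-menth-8-ene
Product: 4 (3S)-6-oxo-3-(prop-1-en-2-yl)heptanal, via vicinal diol 3 (not isolated)
Conditions: H5IO6 (1.1 equiv), THF–H2O, 0 °C → rt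
Reagents that add atoms: water, O
Why: Acid-mediated epoxide hydrolysis followed in the same flask by Malaprade glycol cleavage with periodic acid breaks the ring between the two oxygenated carbons without touching the isopropenyl group or the stereocentre.

Step 3
Reactants: 4 (3S)-6-oxo-3-(prop-1-en-2-yl)heptanal
Product: 6 (5R)-2-methyl-5-(prop-1-en-2-yl)cyclopent-1-ene-1-carbaldehyde, via aldol adduct 5 (not isolated)
Conditions: piperidine (0.1 equiv), AcOH (0.1 equiv), toluene, 60 °C
Reagents that add atoms: none
Why: Amine-catalysed intramolecular aldol condensation (the aldehyde α-carbon adds to the methyl ketone in a five-membered closure, then water is lost) gives the conjugated ring-contracted enal, and the stereocentre is kept because it is not an enolisable position.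

Step 4
Reactants: 6 (5R)-2-methyl-5-(prop-1-en-2-yl)cyclopent-1-ene-1-carbaldehyde
Product: 7 [(5R)-2-methyl-5-(prop-1-en-2-yl)cyclopent-1-en-1-yl]methanol
Conditions: NaBH4, CeCl3·7H2O, MeOH, 0 °C
Reagents that add atoms: none
Why: Luche 1,2-reduction converts the enal into the primary allylic alcohol without conjugate reduction.

Step 5
Reactants: 7 [(5R)-2-methyl-5-(prop-1-en-2-yl)cyclopent-1-en-1-yl]methanol
Product: 8 [(5R)-2-methyl-5-(prop-1-en-2-yl)cyclopent-1-en-1-yl]methyl bromide
Conditions: CBr4, PPh3, CH2Cl2, 0 °C; used at once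
Reagents that add atoms: CBr4 (tetrabromomethane), BrC(Br)(Br)Br
Why: Appel bromination replaces the primary allylic hydroxyl under neutral conditions, which avoids acid-promoted allylic transposition or addition to the isopropenyl group.

Step 6
Reactants: 9 3-hydroxy-3-methylbutanoic acid
Product: 11 3-methyl-3-(triethylsilyloxy)butanoic acid, via bis(triethylsilyl) derivative 10 (not isolated)
Conditions: TESOTf (2.2 equiv), 2,6-lutidine, CH2Cl2, 0 °C; then MeOH, K2CO3 (cat.), 0 °C; aqueous NaH2PO4 work-up
Reagents that add atoms: TESOTf (triethylsilyl trifluoromethanesulfonate), CC[Si](CC)(CC)OS(=O)(=O)C(F)(F)F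
Why: Silyl triflate silylation protects the hindered tertiary alcohol (the acid is silylated as well), and mild methanolysis then cleaves only the labile silyl ester.

Step 7
Reactants: 11 3-methyl-3-(triethylsilyloxy)butanoic acid; 12 (R)-4-benzyl-1,3-oxazolidin-2-one
Product: 14 (4R)-4-benzyl-3-[3-methyl-3-(triethylsilyloxy)butanoyl]-1,3-oxazolidin-2-one, via mixed pivalic anhydride 13 (not isolated)
Conditions: PivCl, Et3N, THF, −20 °C; then 12, LiCl, rt
Reagents that add atoms: none
Why: N-Acylation of the oxazolidinone through the mixed pivalic anhydride avoids an acid chloride that could strip the silyl ether, and the hindered pivaloyl carbonyl is not attacked.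

Step 8
Reactants: 14 (4R)-4-benzyl-3-[3-methyl-3-(triethylsilyloxy)butanoyl]-1,3-oxazolidin-2-one; 8 [(5R)-2-methyl-5-(prop-1-en-2-yl)cyclopent-1-en-1-yl]methyl bromide
Product: 16 (4R)-4-benzyl-3-[(2R)-3-methyl-2-{[(5R)-2-methyl-5-(prop-1-en-2-yl)cyclopent-1-en-1-yl]methyl}-3-(triethylsilyloxy)butanoyl]-1,3-oxazolidin-2-one, via sodium Z-enolate 15 (not isolated)
Conditions: NaN(SiMe3)2, THF, −78 °C; then 8, −78 → −45 °C
Reagents that add atoms: none
Why: Evans asymmetric alkylation, in which the reactive allylic bromide attacks the chelated sodium Z-enolate on the face opposite the benzyl group of the (R)-auxiliary and so sets C7 (2R in the imide), while the low temperature and the poor leaving ability of a tertiary silanolate hold back E1cB loss of the β-silyloxy group.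

Step 9
Reactants: 16 the alkylated imide
Product: 17 (2S)-3-methyl-2-{[(5R)-2-methyl-5-(prop-1-en-2-yl)cyclopent-1-en-1-yl]methyl}-3-(triethylsilyloxy)butan-1-ol
Conditions: LiBH4, THF, 0 °C → rt
Reagents that add atoms: none
Why: Reductive cleavage of the N-acyloxazolidinone with borohydride releases the primary alcohol and the auxiliary without a step that could epimerise C7 (the descriptor changes only through the priority rules).

Step 10
Reactants: 17 the primary alcohol
Product: 18 (2R)-3-methyl-2-{[(5R)-2-methyl-5-(prop-1-en-2-yl)cyclopent-1-en-1-yl]methyl}-3-(triethylsilyloxy)butanal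
Conditions: Dess–Martin periodinane, pyridine, CH2Cl2, 0 °C; used at once
Reagents that add atoms: none
Why: Dess–Martin oxidation under pyridine buffering stops at the aldehyde, and no base strong enough to epimerise the α-centre C7 is present.

Step 11
Reactants: 18 the C8 aldehyde
Product: 20 (1R,7S,8R)-11-(triethylsilyloxy)guaia-4,10(14)-dien-8-ol [(5S,6R,8aR)-3-methyl-8-methylidene-5-[2-(triethylsilyloxy)propan-2-yl]-1,2,4,5,6,7,8,8a-octahydroazulen-6-ol; 8-OH cis to the C7 side chain], via aluminium alkoxide 19 (not isolated)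
Conditions: Me2AlCl (1.5 equiv), CH2Cl2, −78 → −30 °C; aqueous potassium sodium tartrate
Reagents that add atoms: none
Why: Me2AlCl activates the aldehyde, and the C8 carbonyl then reacts with the isopropenyl group in a concerted, asynchronous six-centre ene process in which C9 bonds to C8 while a hydrogen of the C14 methyl passes to oxygen; the aluminium-bound alcohol then loses methane to give alkoxide 19, which removes the proton source and makes the closure irreversible. The closest known reaction type is the Lewis acid promoted type-two carbonyl-ene cyclisation of aldehydes onto 1,1-disubstituted alkenes, known for six- and seven-membered rings. The seven-membered ring closes in the type-two mode, exo with respect to the carbonyl (7-exo-trig at C8, oxygen outside the ring) and endo with respect to the alkene (C9 and C10 both inside the ring, the tether leaving from the central carbon C10). The one new stereocentre, C8, is controlled by the C7 centre set in step 8 through a chair-like bicyclic transition state: the C11 group sits pseudo-equatorial and anti to the incoming C9, and the oxygen must sit pseudo-axial, syn to C14, to take the hydrogen, which puts O8 cis to the C7 side chain (8R). The step needs site selectivity for the 1,1-disubstituted alkene over the more electron-rich C4=C5 alkene and hydrogen transfer from C14 only, and the substrate secures both, because the 1,2-placement of the two arms on C1 and C5 of the cyclopentene brings C9 within reach of C8 whereas bonding to C4 or C5 would need a four-membered or a strained bicyclic transition state, and only the C14 hydrogens can reach the oxygen. C1 and C7 are not touched.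

Step 12
Reactants: 20 (1R,7S,8R)-11-(triethylsilyloxy)guaia-4,10(14)-dien-8-ol
Product: 21 (1R,7S,8R,10S)-11-(triethylsilyloxy)guai-4-en-8-ol
Conditions: H2 (1 atm), PtO2 (5 mol %), EtOAc, rt; stopped after one equivalent of H2
Reagents that add atoms: none
Why: Heterogeneous catalytic hydrogenation adds hydrogen to the 1,1-disubstituted C10=C14 alkene from its open convex face, because in the chair-like ring left by step 11 C8 and its pseudo-axial oxygen lie over the other face, so the C14 methyl ends syn to O8 (10S); a non-coordinating heterogeneous catalyst is chosen so that the hydroxyl cannot steer hydrogen to its own face, and the tetrasubstituted C4=C5 alkene is too hindered to react.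

Step 13
Reactants: 21 (1R,7S,8R,10S)-11-(triethylsilyloxy)guai-4-en-8-ol
Product: 22 (1R,7S,8R,10S)-11-(triethylsilyloxy)guai-4-en-8-yl 2-methylprop-2-enoate
Conditions: methacrylic anhydride, DMAP, Et3N, CH2Cl2, 0 °C → rt
Reagents that add atoms: methacrylic anhydride, CC(=C)C(=O)OC(=O)C(C)=C
Why: DMAP-catalysed acyl transfer (Steglich-type esterification) acylates the secondary C8 alcohol with retention of the configuration set in step 11, while the tertiary oxygen is still silylated.

Step 14
Reactants: 22 the silylated methacrylate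
Product: 23 (1R,7S,8R,10S)-11-hydroxyguai-4-en-8-yl 2-methylprop-2-enoate
Conditions: HF·pyridine, pyridine, THF, 0 °C → rt
Reagents that add atoms: none
Why: Fluoride-driven desilylation with buffered HF·pyridine removes the tertiary triethylsilyl ether under weakly acidic conditions that neither attack the methacrylate nor allow base-mediated acyl migration from O8 to O11.

Step 15
Reactants: 23 the tertiary alcohol
Product: 24 (1R,7S,8R,10S)-11-acetoxyguai-4-en-8-yl 2-methylprop-2-enoate
Conditions: Ac2O (excess), DMAP (1 equiv), Et3N, CH2Cl2, 40 °C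
Reagents that add atoms: acetic anhydride, CC(=O)OC(C)=O
Why: Steglich acetylation by nucleophilic catalysis acylates the hindered tertiary alcohol with excess anhydride and gentle heating, and the absence of an acidic activator avoids ionisation of the tertiary centre.

Step 16
Reactants: 24 the 11-acetate 8-methacrylate
Product: 25 (1R,7S,8R,10S)-11-acetoxy-3-oxoguai-4-en-8-yl 2-methylprop-2-enoate (CNP0318307.1)
Conditions: CrO3, 3,5-dimethylpyrazole (15 equiv each, complex formed at −20 °C), CH2Cl2, −20 °C
Reagents that add atoms: CrO3 (chromium trioxide), O=[Cr](=O)=O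
Why: Allylic C–H oxidation with the CrO3·3,5-dimethylpyrazole complex turns an allylic methylene of the tetrasubstituted C4=C5 alkene into the enone carbonyl, and C3 in the cyclopentene is the open site because C6 is shielded by the fully substituted C7 neighbourhood, the C1 methine is hindered and tertiary, and the electron-poor methacrylate is inert.

Compound list
1 | (S)-limonene, (4S)-1-methyl-4-(prop-1-en-2-yl)cyclohex-1-ene | CC1=CC[C@H](CC1)C(C)=C | starting material
2 | (4S)-1,2-epoxy-p-menth-8-ene (both epoxide diastereomers) | CC1(O2)C2C[C@H](CC1)C(C)=C | intermediate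
3 | (4S)-p-menth-8-ene-1,2-diol (diastereomer mixture) | CC1(O)C(O)C[C@H](CC1)C(C)=C | intermediate
4 | (3S)-6-oxo-3-(prop-1-en-2-yl)heptanal | CC(=O)CC[C@@H](CC=O)C(C)=C | intermediate
5 | 2-hydroxy-2-methyl-5-(prop-1-en-2-yl)cyclopentane-1-carbaldehyde, isopropenyl carbon as in 4, other centres mixed | O=CC1C(C)(O)CC[C@@H]1C(C)=C | intermediate
6 | (5R)-2-methyl-5-(prop-1-en-2-yl)cyclopent-1-ene-1-carbaldehyde | O=CC1=C(C)CC[C@@H]1C(C)=C | intermediate
7 | [(5R)-2-methyl-5-(prop-1-en-2-yl)cyclopent-1-en-1-yl]methanol | OCC1=C(C)CC[C@@H]1C(C)=C | intermediate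
8 | [(5R)-2-methyl-5-(prop-1-en-2-yl)cyclopent-1-en-1-yl]methyl bromide | BrCC1=C(C)CC[C@@H]1C(C)=C | intermediate
9 | 3-hydroxy-3-methylbutanoic acid | CC(C)(O)CC(=O)O | starting material
10 | triethylsilyl 3-methyl-3-(triethylsilyloxy)butanoate | CC[Si](CC)(CC)OC(=O)CC(C)(C)O[Si](CC)(CC)CC | intermediate
11 | 3-methyl-3-(triethylsilyloxy)butanoic acid | CC[Si](CC)(CC)OC(C)(C)CC(=O)O | intermediate
12 | (R)-4-benzyl-1,3-oxazolidin-2-one | O=C1N[C@H](Cc2ccccc2)CO1 | starting material
13 | 2,2-dimethylpropanoic 3-methyl-3-(triethylsilyloxy)butanoic anhydride | CC[Si](CC)(CC)OC(C)(C)CC(=O)OC(=O)C(C)(C)C | intermediate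
14 | (4R)-4-benzyl-3-[3-methyl-3-(triethylsilyloxy)butanoyl]-1,3-oxazolidin-2-one | CC[Si](CC)(CC)OC(C)(C)CC(=O)N1[C@H](Cc2ccccc2)COC1=O | intermediate
15 | sodium (Z)-enolate of 14 | [Na+].[O-]\C(=C/C(C)(C)O[Si](CC)(CC)CC)N1[C@H](Cc2ccccc2)COC1=O | intermediate
16 | (4R)-4-benzyl-3-[(2R)-3-methyl-2-{[(5R)-2-methyl-5-(prop-1-en-2-yl)cyclopent-1-en-1-yl]methyl}-3-(triethylsilyloxy)butanoyl]-1,3-oxazolidin-2-one | O=C([C@H](CC1=C(C)CC[C@@H]1C(C)=C)C(C)(C)O[Si](CC)(CC)CC)N1[C@H](Cc2ccccc2)COC1=O | intermediate
17 | (2S)-3-methyl-2-{[(5R)-2-methyl-5-(prop-1-en-2-yl)cyclopent-1-en-1-yl]methyl}-3-(triethylsilyloxy)butan-1-ol | OC[C@H](CC1=C(C)CC[C@@H]1C(C)=C)C(C)(C)O[Si](CC)(CC)CC | intermediate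
18 | (2R)-3-methyl-2-{[(5R)-2-methyl-5-(prop-1-en-2-yl)cyclopent-1-en-1-yl]methyl}-3-(triethylsilyloxy)butanal | O=C[C@H](CC1=C(C)CC[C@@H]1C(C)=C)C(C)(C)O[Si](CC)(CC)CC | intermediate
19 | chloro(methyl)aluminium alkoxide of 20 | C[Al](Cl)O[C@@H]1CC(=C)[C@H]2CCC(C)=C2C[C@@H]1C(C)(C)O[Si](CC)(CC)CC | intermediate
20 | (1R,7S,8R)-11-(triethylsilyloxy)guaia-4,10(14)-dien-8-ol, 8-OH cis to the C7 side chain | O[C@@H]1CC(=C)[C@H]2CCC(C)=C2C[C@@H]1C(C)(C)O[Si](CC)(CC)CC | intermediate
21 | (1R,7S,8R,10S)-11-(triethylsilyloxy)guai-4-en-8-ol | O[C@@H]1C[C@H](C)[C@H]2CCC(C)=C2C[C@@H]1C(C)(C)O[Si](CC)(CC)CC | intermediate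
22 | (1R,7S,8R,10S)-11-(triethylsilyloxy)guai-4-en-8-yl 2-methylprop-2-enoate | C=C(C)C(=O)O[C@@H]1C[C@H](C)[C@H]2CCC(C)=C2C[C@@H]1C(C)(C)O[Si](CC)(CC)CC | intermediate
23 | (1R,7S,8R,10S)-11-hydroxyguai-4-en-8-yl 2-methylprop-2-enoate | C=C(C)C(=O)O[C@@H]1C[C@H](C)[C@H]2CCC(C)=C2C[C@@H]1C(C)(C)O | intermediate
24 | (1R,7S,8R,10S)-11-acetoxyguai-4-en-8-yl 2-methylprop-2-enoate | C=C(C)C(=O)O[C@@H]1C[C@H](C)[C@H]2CCC(C)=C2C[C@@H]1C(C)(C)OC(C)=O | intermediate
25 | (1R,7S,8R,10S)-11-acetoxy-3-oxoguai-4-en-8-yl 2-methylprop-2-enoate | C=C(C)C(=O)O[C@@H]1C[C@H](C)[C@H]2CC(=O)C(C)=C2C[C@@H]1C(C)(C)OC(C)=O | target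

Total step count: 16. Longest linear sequence: 14 steps (steps 1–5 and 8–16 from 1; steps 6 and 7 form the side branch from 9 and 12).

Steps most likely to fail

Step 11. The closure may run through the alternative ring conformation that places the oxygen on the other face, so that facial selectivity at C8 is reversed or mixed; the fallback sets C8 by reagent control instead. It sets out from 18 and comes back at 21. The closure would then give the 8-epimeric dienol F7, whose hydroxyl lies on the face to which hydrogen must come at C10; hydroxyl-directed hydrogenation with [Ir(cod)(PCy3)(py)]PF6 and H2 in CH2Cl2 would give the 8-epimeric saturated alcohol F8. Dess–Martin oxidation would give the C8 ketone F9, and LiBH(s-Bu)3 in THF at −78 °C, with hydride entering anti to the C7 side chain and the C10 methyl, would give 21.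

Step 8. The enolate may lose silanolate by E1cB elimination, or alkylation at the crowded α-carbon may be too slow; the fallback uses an enolate with no β-leaving group and introduces the C11 oxygen afterwards. It sets out from 12 and 8 and comes back at 17. N-Acylation of 12 (n-BuLi, THF, −78 °C; 3-methylbut-2-enoyl chloride) would give (4R)-4-benzyl-3-(3-methylbut-2-enoyl)-1,3-oxazolidin-2-one F1. Its sodium dienolate (NaN(SiMe3)2, THF, −78 °C) would be alkylated by 8 at the α-carbon, again anti to the benzyl group, to give the α-isopropenyl imide F2 (deconjugative Evans alkylation). LiBH4 would give the homoallylic alcohol F3; hydroxyl-directed epoxidation (VO(acac)2, t-BuOOH) would oxidise only the nearby C11=C12 alkene to the epoxy alcohol F4; LiAlH4 would open the epoxide at its CH2 end to the 1,3-diol F5. TESOTf and 2,6-lutidine would give the bis(triethylsilyl) ether F6, and PPTS in MeOH at 0 °C would free only the primary alcohol, which is 17.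

Step 12. Hydrogen may be delivered to the wrong face of C10=C14, or the alkene may migrate into the ring before it is reduced; the fallback replaces steric control by hydroxyl direction. It sets out from 20 and comes back at 21. Mitsunobu inversion of 20 with 4-nitrobenzoic acid (PPh3, DIAD, THF; the carboxylate enters anti to the C7 side chain) would give the inverted 4-nitrobenzoate F10, and methanolysis (K2CO3, MeOH) would give the 8-epimeric dienol F7. The directed hydrogenation, oxidation and hydride reduction described under step 11, through the 8-epimeric saturated alcohol F8 and the C8 ketone F9, would then lead to 21.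

Further compounds
F1 | step 8 | (4R)-4-benzyl-3-(3-methylbut-2-enoyl)-1,3-oxazolidin-2-one | CC(C)=CC(=O)N1[C@H](Cc2ccccc2)COC1=O
F2 | step 8 | (4R)-4-benzyl-3-[(2R)-3-methyl-2-{[(5R)-2-methyl-5-(prop-1-en-2-yl)cyclopent-1-en-1-yl]methyl}but-3-enoyl]-1,3-oxazolidin-2-one | O=C([C@H](CC1=C(C)CC[C@@H]1C(C)=C)C(C)=C)N1[C@H](Cc2ccccc2)COC1=O
F3 | step 8 | (2R)-3-methyl-2-{[(5R)-2-methyl-5-(prop-1-en-2-yl)cyclopent-1-en-1-yl]methyl}but-3-en-1-ol | OC[C@H](CC1=C(C)CC[C@@H]1C(C)=C)C(C)=C
F4 | step 8 | (2S)-2-(2-methyloxiran-2-yl)-3-[(5R)-2-methyl-5-(prop-1-en-2-yl)cyclopent-1-en-1-yl]propan-1-ol (both epoxide epimers) | OC[C@H](CC1=C(C)CC[C@@H]1C(C)=C)C1(C)CO1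
F5 | step 8 | (2S)-3-methyl-2-{[(5R)-2-methyl-5-(prop-1-en-2-yl)cyclopent-1-en-1-yl]methyl}butane-1,3-diol | OC[C@H](CC1=C(C)CC[C@@H]1C(C)=C)C(C)(C)O
F6 | step 8 | 1,3-bis(triethylsilyl) ether of F5 | CC[Si](CC)(CC)OC[C@H](CC1=C(C)CC[C@@H]1C(C)=C)C(C)(C)O[Si](CC)(CC)CC
F7 | step 11 | (1R,7S,8S)-11-(triethylsilyloxy)guaia-4,10(14)-dien-8-ol, 8-OH trans to the C7 side chain | O[C@H]1CC(=C)[C@H]2CCC(C)=C2C[C@@H]1C(C)(C)O[Si](CC)(CC)CC
F8 | step 11 | (1R,7S,8S,10S)-11-(triethylsilyloxy)guai-4-en-8-ol | O[C@H]1C[C@H](C)[C@H]2CCC(C)=C2C[C@@H]1C(C)(C)O[Si](CC)(CC)CC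
F9 | step 11 | (1R,7R,10S)-11-(triethylsilyloxy)guai-4-en-8-one | O=C1C[C@H](C)[C@H]2CCC(C)=C2C[C@@H]1C(C)(C)O[Si](CC)(CC)CC
F10 | step 12 | (1R,7S,8S)-11-(triethylsilyloxy)guaia-4,10(14)-dien-8-yl 4-nitrobenzoate | O=C(O[C@H]1CC(=C)[C@H]2CCC(C)=C2C[C@@H]1C(C)(C)O[Si](CC)(CC)CC)c1ccc(cc1)[N+](=O)[O-]
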